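**Retrosynthetic overview**

1. Ring locants: O1, C2 (CH3), C3 (CH2OH), C4 (CH2CO2R arm), C5 (CO2Me), C6 (=CH–O). The last disconnection removes three O-benzyl groups (primary alcohol and catechol).
2. Key disconnection: the dihydropyran is opened at C4–C5 and O1–C6 together, giving an acyclic δ-hydroxy (E)-enoate that already carries the hydroxytyrosyl ester, plus methyl propiolate. Forward, this is an alkoxide-triggered oxa-Michael/Michael annulation in which the C4–C5 bond closes the ring and sets C4.
3. Enabling feature: ring atoms O1–C6H=C5(CO2Me) are a β-alkoxyacrylate, the adduct of the C2 oxygen with a propiolate, so C5 is a carbanion at the moment O1–C6 forms. C4 carries a CH2CO2R arm, so it is the β-carbon of an enoate three bonds from O1, in a 6-exo relationship to that carbanion.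
4. The hydroxy enoate comes from cross-metathesis of an anti homoallylic alcohol (C2 and C3 stereocenters) with the acrylate of O,O-dibenzyl hydroxytyrosol. The alcohol comes from Sharpless epoxidation of (E)-crotyl alcohol and vinyl cuprate opening at the epoxide carbon next to CH2OH.
5. Ring formation order: the dihydropyran is the only ring made (key step); the arene is purchased.

Key step: step 7

Remark: (E)-but-2-en-1-ol of high geometric purity, hydroxytyrosol and methyl propiolate are taken as purchased; the ring locants above are used throughout.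

**Step 1**
Reactants: 1 (E)-but-2-en-1-ol
Product: 2 [(2S,3S)-3-methyloxiran-2-yl]methanol
Conditions: Ti(OiPr)4 (5 mol%), L-(+)-diethyl tartrate (6 mol%), t-BuOOH, 4 Å MS, CH2Cl2, −20 °C
Reagents that add atoms: tert-butyl hydroperoxide, CC(C)(C)OO
Why: Sharpless asymmetric epoxidation; the titanium L-(+)-tartrate catalyst delivers oxygen to one face of the (E)-allylic alcohol and sets both epoxide carbons as (2S,3S).

**Step 2**
Reactants: 2 [(2S,3S)-3-methyloxiran-2-yl]methanol
Product: 3 (2R,3S)-2-ethenylbutane-1,3-diol
Conditions: CH2=CHMgBr (3.5 equiv), CuI (15 mol%), THF, −30 → −10 °C; aq NH4Cl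
Reagents that add atoms: vinylmagnesium bromide, C=C[Mg]Br
Why: Copper-catalysed SN2 opening of a 2,3-epoxy alcohol by a vinyl Grignard reagent should occur at the epoxide carbon next to CH2OH, guided by the neighbouring oxygen, with inversion, giving the anti 1,3-diol while the carbinol center is retained.

**Step 3**
Reactants: 3 (2R,3S)-2-ethenylbutane-1,3-diol
Product: 4 (2S,3R)-3-[(benzyloxy)methyl]pent-4-en-2-ol
Conditions: Ag2O (1.5 equiv), BnBr (1.1 equiv), CH2Cl2, rt
Reagents that add atoms: benzyl bromide, BrCc1ccccc1
Why: Ag2O-mediated Williamson etherification of a diol should stop at mono-alkylation of the less hindered primary hydroxyl; no stereocenter is touched.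

**Step 4**
Reactants: 5 2-(3,4-dihydroxyphenyl)ethanol (hydroxytyrosol)
Product: 6 2-[3,4-bis(benzyloxy)phenyl]ethanol
Conditions: BnBr (2.2 equiv), K2CO3, acetone, reflux
Reagents that add atoms: benzyl bromide, BrCc1ccccc1
Why: Williamson etherification under carbonate conditions alkylates only the acidic phenols and leaves the aliphatic alcohol free.

**Step 5**
Reactants: 6 2-[3,4-bis(benzyloxy)phenyl]ethanol
Product: 7 2-[3,4-bis(benzyloxy)phenyl]ethyl prop-2-enoate
Conditions: CH2=CHCOCl, Et3N, CH2Cl2, 0 °C
Reagents that add atoms: acryloyl chloride, C=CC(=O)Cl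
Why: Acylation of a primary alcohol with an acid chloride and amine base is a standard esterification.

**Step 6**
Reactants: 4 (2S,3R)-3-[(benzyloxy)methyl]pent-4-en-2-ol; 7 2-[3,4-bis(benzyloxy)phenyl]ethyl prop-2-enoate
Product: 8 2-[3,4-bis(benzyloxy)phenyl]ethyl (2E,4R,5S)-4-[(benzyloxy)methyl]-5-hydroxyhex-2-enoate
Conditions: second-generation Hoveyda–Grubbs catalyst [RuCl2(H2IMes)(=CH-C6H4-2-OiPr)] (5 mol%), 7 (2 equiv), CH2Cl2, 40 °C
Reagents that add atoms: none
Why: Olefin cross-metathesis of a terminal alkene with an acrylate, which homodimerises slowly, should give the (E)-enoate under thermodynamic control and tolerates the free hydroxyl; the two stereocenters are not involved.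

**Step 7**
Reactants: 8 2-[3,4-bis(benzyloxy)phenyl]ethyl (2E,4R,5S)-4-[(benzyloxy)methyl]-5-hydroxyhex-2-enoate; 9 methyl prop-2-ynoate (methyl propiolate)
Product: 13 methyl (2S,3R,4S)-3-[(benzyloxy)methyl]-4-{2-[2-(3,4-bis(benzyloxy)phenyl)ethoxy]-2-oxoethyl}-2-methyl-3,4-dihydro-2H-pyran-5-carboxylate, via potassium alkoxide 10 (not isolated), via potassium allenolate 11 (not isolated), via potassium ester enolate 12 (not isolated)
Conditions: KH (1.05 equiv), THF (0.02 M), 0 °C; then 9 (1.1 equiv, slow addition), −78 → −40 °C; AcOH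
Reagents that add atoms: none
Why: Proposed new method: potassium alkoxide 10 adds to the β-carbon of methyl propiolate (oxa-Michael) to give the β-alkoxy allenolate 11, whose α-carbon (the future C5) attacks the β-carbon of the tethered (E)-enoate in a Michael addition that closes the dihydropyran and leaves ester enolate 12, which AcOH protonates. The closest known reaction type is the base-mediated tandem oxa-Michael/Michael annulation of phenoxides bearing an ortho Michael acceptor with alkynoates (4H-chromene synthesis), together with the trapping by carbon electrophiles of allenolates generated by conjugate addition to propiolates; an aliphatic secondary alkoxide with a simple enoate acceptor has not been shown. The ring closes in the 6-exo-trig mode and the enol ether C=C arrives at the correct oxidation level without adjustment. The new stereocenter at C4 is set by the two existing centers: in the chair-like transition state the C2 methyl is equatorial, the C3 hydrogen eclipses the enoate C=C (minimal A(1,3) strain) so that CH2OBn is axial, and the allenolate carbon bonds to the enoate face anti to CH2OBn, which should give the 3,4-trans (4S) product with the new CH2CO2R arm pseudoaxial and free of A(1,2) strain against CO2Me. The step needs C–C ring closure to outrun protonation of the vinyl anion and needs the alkoxide to choose the propiolate over the enoate; the first is addressed by an aprotic dilute medium in which KH leaves only H2 and by slow addition of the propiolate at −78 °C, the second by the much higher electrophilicity of the ynoate and by the fact that intramolecular oxa-Michael addition would give a strained oxetane.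

**Step 8**
Reactants: 13 methyl (2S,3R,4S)-3-[(benzyloxy)methyl]-4-{2-[2-(3,4-bis(benzyloxy)phenyl)ethoxy]-2-oxoethyl}-2-methyl-3,4-dihydro-2H-pyran-5-carboxylate
Product: 14 methyl (2S,3R,4S)-4-{2-[2-(3,4-dihydroxyphenyl)ethoxy]-2-oxoethyl}-3-(hydroxymethyl)-2-methyl-3,4-dihydro-2H-pyran-5-carboxylate
Conditions: H2 (1 atm), Pd/C (10% Pd), EtOAc, rt
Reagents that add atoms: none
Why: Heterogeneous hydrogenolysis should cleave the three benzyl ethers under neutral conditions, while the trisubstituted push–pull C=C of the vinylogous carbonate is not expected to be reduced at 1 atm and no stereocenter is affected.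

**Compound list**

1 | (E)-but-2-en-1-ol | C/C=C/CO | starting material
2 | [(2S,3S)-3-methyloxiran-2-yl]methanol | C[C@@H]1O[C@H]1CO | intermediate
3 | (2R,3S)-2-ethenylbutane-1,3-diol | C[C@H](O)[C@@H](CO)C=C | intermediate
4 | (2S,3R)-3-[(benzyloxy)methyl]pent-4-en-2-ol | C[C@H](O)[C@@H](COCc1ccccc1)C=C | intermediate
5 | 2-(3,4-dihydroxyphenyl)ethanol (hydroxytyrosol) | OCCc1ccc(O)c(O)c1 | starting material
6 | 2-[3,4-bis(benzyloxy)phenyl]ethanol | OCCc1ccc(OCc2ccccc2)c(OCc3ccccc3)c1 | intermediate
7 | 2-[3,4-bis(benzyloxy)phenyl]ethyl prop-2-enoate | C=CC(=O)OCCc1ccc(OCc2ccccc2)c(OCc3ccccc3)c1 | intermediate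
8 | 2-[3,4-bis(benzyloxy)phenyl]ethyl (2E,4R,5S)-4-[(benzyloxy)methyl]-5-hydroxyhex-2-enoate | C[C@H](O)[C@@H](COCc1ccccc1)/C=C/C(=O)OCCc2ccc(OCc3ccccc3)c(OCc4ccccc4)c2 | intermediate
9 | methyl prop-2-ynoate (methyl propiolate) | COC(=O)C#C | starting material
10 | potassium alkoxide (O-deprotonated 8) | C[C@H]([O-])[C@@H](COCc1ccccc1)/C=C/C(=O)OCCc2ccc(OCc3ccccc3)c(OCc4ccccc4)c2.[K+] | intermediate
11 | potassium allenolate (oxa-Michael adduct of the alkoxide to methyl propiolate) | COC([O-])=C=CO[C@@H](C)[C@@H](COCc1ccccc1)/C=C/C(=O)OCCc2ccc(OCc3ccccc3)c(OCc4ccccc4)c2.[K+] | intermediate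
12 | potassium ester enolate (cyclised, before protonation) | COC(=O)C1=CO[C@@H](C)[C@@H](COCc2ccccc2)[C@@H]1C=C([O-])OCCc3ccc(OCc4ccccc4)c(OCc5ccccc5)c3.[K+] | intermediate
13 | methyl (2S,3R,4S)-3-[(benzyloxy)methyl]-4-{2-[2-(3,4-bis(benzyloxy)phenyl)ethoxy]-2-oxoethyl}-2-methyl-3,4-dihydro-2H-pyran-5-carboxylate | COC(=O)C1=CO[C@@H](C)[C@@H](COCc2ccccc2)[C@@H]1CC(=O)OCCc3ccc(OCc4ccccc4)c(OCc5ccccc5)c3 | intermediate
14 | methyl (2S,3R,4S)-4-{2-[2-(3,4-dihydroxyphenyl)ethoxy]-2-oxoethyl}-3-(hydroxymethyl)-2-methyl-3,4-dihydro-2H-pyran-5-carboxylate (CNP0204147.2) | COC(=O)C1=CO[C@@H](C)[C@@H](CO)[C@@H]1CC(=O)OCCc2ccc(O)c(O)c2 | target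

**Step count**

Total steps: 8. Longest linear sequence: 6 steps (steps 1, 2, 3, 6, 7, 8); steps 4 and 5 build the acrylate arm.

**Steps most likely to fail**

Step 7 (proposed new method). The vinyl anion may be protonated before it cyclises, by proton transfer from the acidic alkyne C–H of 9 or from the γ-C–H of the enoate. That would stop the sequence at the acyclic ether, and facial selectivity at C4 may also be incomplete. The fallback uses known chemistry, sets out from 8 and returns at 13. Amine-catalysed oxa-Michael addition of 8 to 9 (N-methylmorpholine, CH2Cl2, rt) should give the (E)-β-alkoxyacrylate diester F1. Iodination–elimination (NIS, AcOH, CH2Cl2; then Et3N) should give the (Z)-α-iodo-β-alkoxyacrylate F2. Intramolecular reductive conjugate addition of the vinyl iodide to the enoate, mediated by Ni(cod)2 (zerovalent nickel) with Et3N and Et3SiH in MeCN, is a known 6-exo closure for vinyl iodides with tethered enoates. It forms the same C4–C5 bond under the same substrate control and returns to 13.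

Step 2. The cuprate may attack the epoxide carbon bearing the small methyl group instead, and the small water-soluble diol may be lost on isolation. The fallback sets out from 2 and returns at 3. Oxidation of 2 (RuCl3 cat., NaIO4, MeCN/CCl4/H2O) should give the glycidic acid (2R,3S)-3-methyloxirane-2-carboxylic acid F3. Organocuprate opening of a 2,3-epoxy acid is directed to the α-carbon by the carboxylate; with (CH2=CH)2CuLi in THF at −40 °C it should give, with inversion, (2S,3S)-2-ethenyl-3-hydroxybutanoic acid F4. Reduction with LiAlH4 in THF returns diol 3.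

Step 6. Cross-metathesis at the branched allylic position may be slow, with self-metathesis of 7 and catalyst decay leaving 4 unconverted. The fallback replaces metathesis by carbonyl olefination, sets out from 4 (with 6 for the ester arm) and returns at 8. Ozonolysis of 4 (O3, CH2Cl2, −78 °C; Me2S) should give the β-hydroxy aldehyde (2R,3S)-2-[(benzyloxy)methyl]-3-hydroxybutanal F5. Esterification of 6 with diethylphosphonoacetic acid (DCC, DMAP, CH2Cl2) should give the phosphonate 2-[3,4-bis(benzyloxy)phenyl]ethyl 2-(diethoxyphosphoryl)acetate F6. Horner–Wadsworth–Emmons olefination of F5 with F6 under mild Masamune–Roush conditions (LiCl, i-Pr2NEt, MeCN) should give (E)-enoate 8.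

**Further compounds**

F1 | step 7 | 2-[3,4-bis(benzyloxy)phenyl]ethyl (2E,4R,5S)-4-[(benzyloxy)methyl]-5-{[(1E)-3-methoxy-3-oxoprop-1-en-1-yl]oxy}hex-2-enoate | COC(=O)/C=C/O[C@@H](C)[C@@H](COCc1ccccc1)/C=C/C(=O)OCCc2ccc(OCc3ccccc3)c(OCc4ccccc4)c2
F2 | step 7 | 2-[3,4-bis(benzyloxy)phenyl]ethyl (2E,4R,5S)-4-[(benzyloxy)methyl]-5-{[(1Z)-2-iodo-3-methoxy-3-oxoprop-1-en-1-yl]oxy}hex-2-enoate | COC(=O)/C(I)=C/O[C@@H](C)[C@@H](COCc1ccccc1)/C=C/C(=O)OCCc2ccc(OCc3ccccc3)c(OCc4ccccc4)c2
F3 | step 2 | (2R,3S)-3-methyloxirane-2-carboxylic acid | C[C@@H]1O[C@H]1C(=O)O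
F4 | step 2 | (2S,3S)-2-ethenyl-3-hydroxybutanoic acid | C[C@H](O)[C@@H](C(=O)O)C=C
F5 | step 6 | (2R,3S)-2-[(benzyloxy)methyl]-3-hydroxybutanal | C[C@H](O)[C@@H](COCc1ccccc1)C=O
F6 | step 6 | 2-[3,4-bis(benzyloxy)phenyl]ethyl 2-(diethoxyphosphoryl)acetate | CCOP(=O)(CC(=O)OCCc1ccc(OCc2ccccc2)c(OCc3ccccc3)c1)OCC
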